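The quinone ring (C1=O, C2–OAr, C3–CH2CH2Ar, C4=O, C5H=C6H) is built rather than bought, at the hydroquinone monomethyl ether level, from an open-chain (3E,5Z)-dienyl diazomethyl ketone. On irradiation a Wolff 1,2-shift moves the dienyl carbon from the acyl carbon to the diazo carbon (C5–C6 bond). The dienylketene then closes by 6π-electrocyclisation (C4–C3 bond) and enolises. The step exploits the unsubstituted C5H=C6H edge next to the contiguous O, O, alkyl, O pattern of this ring and places all four substituents regiospecifically. A B-alkyl Suzuki reaction closes the 18-membered ring; demethylation and mild oxidation finish.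

Key step: step 6

Remark: the target has no stereocentre and its 18-membered ring is taken as conformationally mobile, so it is achiral. Only the C=C geometry of the open-chain intermediates needs control.

Step 1
Reactants: 1 5-bromo-2-methoxyphenol; 2 [4-(3-methoxy-3-oxopropyl)phenyl]boronic acid
Product: 3 methyl 3-[4-(5-bromo-2-methoxyphenoxy)phenyl]propanoate
Conditions: Cu(OAc)2 (2 equiv), pyridine, 4 Å MS, CH2Cl2, rt
Reagents that add atoms: none
Why: Chan–Lam–Evans O-arylation should form the A–O–B diaryl ether at room temperature without touching the aryl bromide or the ester; no stereocentre is formed.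

Step 2
Reactants: 3 methyl 3-[4-(5-bromo-2-methoxyphenoxy)phenyl]propanoate
Product: 4 3-[4-(5-bromo-2-methoxyphenoxy)phenyl]propanal
Conditions: DIBAL-H (1.05 equiv), CH2Cl2, −78 °C; MeOH, aq. Rochelle salt
Reagents that add atoms: none
Why: Partial ester reduction with DIBAL-H should stop at the aldehyde, because the tetrahedral aluminium hemiacetal persists at −78 °C until the quench.

Step 3
Reactants: 5 3-ethenylphenol (3-vinylphenol); 6 methyl (E)-4-chloro-3-methoxybut-2-enoate
Product: 7 methyl (E)-4-(3-ethenylphenoxy)-3-methoxybut-2-enoate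
Conditions: K2CO3, NaI (cat.), acetone, 50 °C
Reagents that add atoms: none
Why: Williamson ether synthesis (SN2 at the allylic chloride) should install ring C on the future quinone C2 carbon; the E geometry (ester cis to the CH2O carbon) is not touched.

Step 4
Reactants: 7 methyl (E)-4-(3-ethenylphenoxy)-3-methoxybut-2-enoate; 4 3-[4-(5-bromo-2-methoxyphenoxy)phenyl]propanal
Product: 9 (2E,4Z)-7-[4-(5-bromo-2-methoxyphenoxy)phenyl]-4-(3-ethenylphenoxy)-3-methoxyhepta-2,4-dienoic acid, via 6-{2-[4-(5-bromo-2-methoxyphenoxy)phenyl]ethyl}-5-(3-ethenylphenoxy)-4-methoxy-5,6-dihydro-2H-pyran-2-one 8 (not isolated)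
Conditions: LDA (1.05 equiv), THF, −78 °C; add 4, −78 → 0 °C; KOt-Bu (1.5 equiv), 0 °C → rt; cold dil. HCl to pH 4
Reagents that add atoms: none
Why: A vinylogous aldol addition at the γ-carbon (acidified by OAr) is trapped irreversibly by lactonisation onto the cis ester (kavalactone-type closure), and the known E1cB ring opening of 5,6-dihydropyran-2-ones should then keep the carboxyl cis to C4 (2E) and place the arylethyl chain trans to C3 (4Z), erasing both lactone stereocentres.

Step 5
Reactants: 9 (2E,4Z)-7-[4-(5-bromo-2-methoxyphenoxy)phenyl]-4-(3-ethenylphenoxy)-3-methoxyhepta-2,4-dienoic acid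
Product: 11 (3E,5Z)-8-[4-(5-bromo-2-methoxyphenoxy)phenyl]-1-diazo-5-(3-ethenylphenoxy)-4-methoxyocta-3,5-dien-2-one, via (2E,4Z)-dienoyl chloride 10 (not isolated)
Conditions: 1-chloro-N,N,2-trimethylprop-1-en-1-amine (Ghosez reagent), CH2Cl2, 0 °C; then CH2N2 (excess), Et2O, 0 °C
Reagents that add atoms: diazomethane, C=[N+]=[N-]
Why: Acylation of diazomethane (first stage of the Arndt–Eistert sequence) by an acid chloride made under neutral conditions should spare the enol ethers, and the electron-rich trisubstituted enoyl C=C is a poor dipolarophile, so both alkene geometries are carried through.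

Step 6
Reactants: 11 (3E,5Z)-8-[4-(5-bromo-2-methoxyphenoxy)phenyl]-1-diazo-5-(3-ethenylphenoxy)-4-methoxyocta-3,5-dien-2-one
Product: 14 2-{2-[4-(5-bromo-2-methoxyphenoxy)phenyl]ethyl}-3-(3-ethenylphenoxy)-4-methoxyphenol, via (3E,5Z)-dienylketene 12 (not isolated), via 6-substituted cyclohexa-2,4-dien-1-one 13 (not isolated)
Conditions: hν (440 nm LED), toluene (5 mM), rt; then 80 °C, 1 h
Reagents that add atoms: none
Why: Excitation of the s-Z diazoketone expels N2 with 1,2-migration of alkenyl carbon C3 of 11 from the carbonyl carbon to the former diazo carbon (Wolff rearrangement, geometry of the migrating alkene retained), which makes the future quinone C5–C6 bond and gives dienylketene 12. Because the 3E geometry holds the ketene arm and the C(OAr)=CH unit cis on the central double bond, 12 should undergo thermal disrotatory 6π-electrocyclisation (all-carbon six-membered ring, ketene carbon to the terminal diene CH), which makes the future C4–C3 bond and gives dienone 13. Enolisation of 13 erases its only sp3 ring carbon, so no stereocentre remains and aromatisation makes the sequence irreversible. The closest known reactions are the photochemical Wolff entry to vinylketenes, the dienylketene-to-phenol closure that ends the Danheiser, Dötz and Moore benzannulations, and Wolff-based benzannulations of dienyl diazo carbonyl compounds. Regiochemistry is fixed by connectivity alone: OH ends para to OMe, with OAr and the arylethyl chain between them. Chemoselectivity needs three things: metal-free visible light (no carbenoid cyclopropanation of the C5=C6 enol ether, no excitation of ArBr or styrene), the 5Z geometry that turns the chain outward at the closing terminus, and high dilution so that phenol 14 is not acylated by ketene 12.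

Step 7
Reactants: 14 2-{2-[4-(5-bromo-2-methoxyphenoxy)phenyl]ethyl}-3-(3-ethenylphenoxy)-4-methoxyphenol
Product: 16 macrocyclic bis(bibenzyl) with ring Q as 4-methoxyphenol and ring B as methyl ether (di-O-methyl dihydromarchantinquinone), via B-alkyl-9-BBN derivative 15 (not isolated)
Conditions: 9-BBN-H (2.5 equiv), THF, rt; then slow addition to PdCl2(dppf) (15 mol %), AsPh3, Cs2CO3, DMF–THF–H2O, 60 °C, final 1 mM
Reagents that add atoms: none
Why: Anti-Markovnikov hydroboration of the styrene followed by intramolecular B-alkyl Suzuki–Miyaura coupling with the ring-B bromide should give the saturated B–C ethano bridge and the 18-membered ring directly; the extra 9-BBN covers the phenol O–H, which aqueous base frees again.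

Step 8
Reactants: 16 di-O-methyl dihydromarchantinquinone
Product: 17 dihydromarchantinquinone (macrocyclic hydroquinone with free ring-B phenol)
Conditions: BBr3 (6 equiv), CH2Cl2, −78 → 0 °C, argon; H2O
Reagents that add atoms: none
Why: Lewis-acid aryl methyl ether cleavage with BBr3 should remove both methyl groups, while the two diaryl ether bonds, which cannot undergo SN2 at carbon, are left intact.

Step 9
Reactants: 17 dihydromarchantinquinone
Product: 18 marchantinquinone
Conditions: Ag2O (1.2 equiv), Na2SO4, Et2O–CH2Cl2, rt, 15 min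
Reagents that add atoms: none
Why: Two-electron oxidation of a hydroquinone to the 1,4-benzoquinone with Ag2O is much faster than oxidation of the isolated 2-aryloxy-4-alkylphenol of ring B, so near-stoichiometric oxidant and a short contact time should be chemoselective.

Compound list
1 | 5-bromo-2-methoxyphenol | COc1ccc(Br)cc1O | starting material
2 | [4-(3-methoxy-3-oxopropyl)phenyl]boronic acid | COC(=O)CCc1ccc(cc1)B(O)O | starting material
3 | methyl 3-[4-(5-bromo-2-methoxyphenoxy)phenyl]propanoate | COC(=O)CCc1ccc(Oc2cc(Br)ccc2OC)cc1 | intermediate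
4 | 3-[4-(5-bromo-2-methoxyphenoxy)phenyl]propanal | O=CCCc1ccc(Oc2cc(Br)ccc2OC)cc1 | intermediate
5 | 3-ethenylphenol | C=Cc1cccc(O)c1 | starting material
6 | methyl (E)-4-chloro-3-methoxybut-2-enoate | COC(=O)/C=C(/OC)CCl | starting material
7 | methyl (E)-4-(3-ethenylphenoxy)-3-methoxybut-2-enoate | COC(=O)/C=C(/OC)COc1cccc(C=C)c1 | intermediate
8 | 6-{2-[4-(5-bromo-2-methoxyphenoxy)phenyl]ethyl}-5-(3-ethenylphenoxy)-4-methoxy-5,6-dihydro-2H-pyran-2-one (racemic, cis/trans mixture) | O=C1C=C(OC)C(Oc2cccc(C=C)c2)C(CCc2ccc(Oc3cc(Br)ccc3OC)cc2)O1 | intermediate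
9 | (2E,4Z)-7-[4-(5-bromo-2-methoxyphenoxy)phenyl]-4-(3-ethenylphenoxy)-3-methoxyhepta-2,4-dienoic acid | OC(=O)/C=C(OC)\C(Oc1cccc(C=C)c1)=C\CCc1ccc(Oc2cc(Br)ccc2OC)cc1 | intermediate
10 | (2E,4Z)-7-[4-(5-bromo-2-methoxyphenoxy)phenyl]-4-(3-ethenylphenoxy)-3-methoxyhepta-2,4-dienoyl chloride | ClC(=O)/C=C(OC)\C(Oc1cccc(C=C)c1)=C\CCc1ccc(Oc2cc(Br)ccc2OC)cc1 | intermediate
11 | (3E,5Z)-8-[4-(5-bromo-2-methoxyphenoxy)phenyl]-1-diazo-5-(3-ethenylphenoxy)-4-methoxyocta-3,5-dien-2-one | [N-]=[N+]=CC(=O)/C=C(OC)\C(Oc1cccc(C=C)c1)=C\CCc1ccc(Oc2cc(Br)ccc2OC)cc1 | intermediate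
12 | (3E,5Z)-8-[4-(5-bromo-2-methoxyphenoxy)phenyl]-5-(3-ethenylphenoxy)-4-methoxyocta-1,3,5-trien-1-one (dienylketene) | O=C=C/C=C(OC)\C(Oc1cccc(C=C)c1)=C\CCc1ccc(Oc2cc(Br)ccc2OC)cc1 | intermediate
13 | 6-{2-[4-(5-bromo-2-methoxyphenoxy)phenyl]ethyl}-5-(3-ethenylphenoxy)-4-methoxycyclohexa-2,4-dien-1-one (racemic, transient) | O=C1C=CC(OC)=C(Oc2cccc(C=C)c2)C1CCc1ccc(Oc2cc(Br)ccc2OC)cc1 | intermediate
14 | 2-{2-[4-(5-bromo-2-methoxyphenoxy)phenyl]ethyl}-3-(3-ethenylphenoxy)-4-methoxyphenol | Oc1ccc(OC)c(Oc2cccc(C=C)c2)c1CCc1ccc(Oc2cc(Br)ccc2OC)cc1 | intermediate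
15 | 3-{3-[2-(9-borabicyclo[3.3.1]nonan-9-yl)ethyl]phenoxy}-2-{2-[4-(5-bromo-2-methoxyphenoxy)phenyl]ethyl}-4-methoxyphenol | Oc1ccc(OC)c(Oc2cccc(CCB3C4CCCC3CCC4)c2)c1CCc1ccc(Oc2cc(Br)ccc2OC)cc1 | intermediate
16 | di-O-methyl dihydromarchantinquinone (18-membered macrocycle; ring Q 4-methoxyphenol, ring B methyl ether) | Oc1ccc(OC)c2c1CCc1ccc(cc1)Oc1cc(ccc1OC)CCc1cccc(c1)O2 | intermediate
17 | dihydromarchantinquinone (macrocyclic hydroquinone, free ring-B phenol) | Oc1ccc(O)c2c1CCc1ccc(cc1)Oc1cc(ccc1O)CCc1cccc(c1)O2 | intermediate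
18 | marchantinquinone | O=C1C=CC(=O)C2=C1CCc1ccc(cc1)Oc1cc(ccc1O)CCc1cccc(c1)O2 | target

Total step count: 9. Longest linear sequence: 8 (steps 1, 2, 4, 5, 6, 7, 8, 9).

Steps most likely to fail

Step 6. Three processes could drain material: photoisomerisation about the central C3=C4 bond, carbene-type side reactions, and interception of the ketene by the phenol already formed. The fallback sets out from 11 and separates the two bond formations.
- A silver benzoate/Et3N-catalysed Wolff rearrangement in aqueous THF in the dark traps the ketene as (3E,5Z)-8-[4-(5-bromo-2-methoxyphenoxy)phenyl]-5-(3-ethenylphenoxy)-4-methoxyocta-3,5-dienoic acid F1.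
- Classical cyclodehydration of this dienylacetic acid with Ac2O/NaOAc (100 °C, BHT), as in Stobbe-type benzannulations, should give 2-{2-[4-(5-bromo-2-methoxyphenoxy)phenyl]ethyl}-3-(3-ethenylphenoxy)-4-methoxyphenyl acetate F2.
- Methanolysis (K2CO3, MeOH) comes back to the route at 14.

Step 4. The dienolate could attack through its α-carbon, the aldehyde could be enolised, or the ring opening could be incomplete or poorly selective in alkene geometry. The fallback sets out from 7.
- Silylation (LDA, TMSCl) gives the Brassard-type diene {[4-(3-ethenylphenoxy)-1,3-dimethoxybuta-1,3-dien-1-yl]oxy}trimethylsilane F3.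
- Its Lewis-acid-promoted hetero-Diels–Alder reaction with 4 (Et2AlCl, CH2Cl2, −78 °C) is inherently γ-selective.
- This comes back to the route at lactone 8, which is now isolated and opened separately with KOt-Bu to give 9.

Step 7. Oligomerisation could outrun ring closure, and the alkylborane could be lost by protodeboronation or β-hydride elimination. The fallback sets out from 14.
- An intramolecular Mizoroki–Heck reaction (Pd(OAc)2, P(o-tol)3, Et3N, DMF, high dilution, 100 °C) closes the ring as the (E)-stilbene macrocycle F4.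
- Hydrogenation (H2, Pd/C, EtOAc) comes back to the route at 16.

Further compounds
F1 | step 6 | (3E,5Z)-8-[4-(5-bromo-2-methoxyphenoxy)phenyl]-5-(3-ethenylphenoxy)-4-methoxyocta-3,5-dienoic acid | OC(=O)C/C=C(OC)\C(Oc1cccc(C=C)c1)=C\CCc1ccc(Oc2cc(Br)ccc2OC)cc1
F2 | step 6 | 2-{2-[4-(5-bromo-2-methoxyphenoxy)phenyl]ethyl}-3-(3-ethenylphenoxy)-4-methoxyphenyl acetate | CC(=O)Oc1ccc(OC)c(Oc2cccc(C=C)c2)c1CCc1ccc(Oc2cc(Br)ccc2OC)cc1
F3 | step 4 | {[4-(3-ethenylphenoxy)-1,3-dimethoxybuta-1,3-dien-1-yl]oxy}trimethylsilane (alkene geometry not defined) | COC(O[Si](C)(C)C)=CC(OC)=COc1cccc(C=C)c1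
F4 | step 7 | (E)-stilbene macrocycle (B–C bridge CH=CH, otherwise as 16) | Oc1ccc(OC)c2c1CCc1ccc(cc1)Oc1cc(ccc1OC)/C=C/c1cccc(c1)O2
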